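**Plan**

1. Ring numbering used throughout: C1 (isopropenyl, central carbon C13), C2=C3(CH3), C4 (C7H2–OAr), C5 (quaternary, CH3 and acid arm), C6.
2. Retrosynthesis: cut the C7–OAr ether bond, then the CH=CH bond that lengthens the C5 arm and the C13=CH2 bond. This folds both arms back into a cis-fused γ-lactone with an acetyl group on C1. Then reconnect C13 to C7 and cut C4–C5 and C1–C6.
3. Enabling feature: C1 and C4 lie cis on either side of the C2=C3 double bond and each carries one exocyclic carbon. A C13–C7 bond therefore makes a bicyclo[2.2.2]octene with C1/C4 as bridgeheads and C13–C7 as a masked o-quinone bridge, i.e. the [4+2] adduct of dearomatised 2-methoxy-4-methylphenol and a methallyl unit tethered through the ketal oxygen.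
4. Forward: oxidative ketalisation of the phenol with methallyl alcohol and intramolecular Diels–Alder close the cyclohexene and an oxolane in one flask. The bridge is opened (MeMgBr, then H5IO6) to the acetyl lactone. Methylenation, lactone reduction, two-carbon extension of the C5 arm and late attachment of the coumarin follow.
5. Stereochemistry: the ketal carbon is set by a chiral trivalent iodine reagent. The tether relays it to C1, C4 and C5 in the cycloaddition, and no later step touches these centres.

Key step: step 1

Assumption: the (R,R)-iodoarene is taken to deliver the (6R)-ketal; if the sense of induction proves opposite, its mirror-image reagent is used in the same way.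

**Route**

Step 1
Reactants: 1 2-methoxy-4-methylphenol; 2 2-methylprop-2-en-1-ol
Product: 4 tricyclic keto ketal, via mixed quinone ketal 3 (not isolated)
Conditions: 2-iodo-1,3-bis[(R)-1-(mesitylcarbamoyl)ethoxy]benzene (1.1 equiv), mCPBA (1.05 equiv), AcOH, CH2Cl2, rt (pre-oxidation, no peracid left); then 2 (10 equiv), −40 °C, slow addition of 1; then rt → 40 °C
Reagents that add atoms: none
Why: Proposed new method: the trivalent iodine centre, made in the flask from the C2-symmetric lactamide iodoarene, takes up the phenol oxygen of 1 by ligand exchange, and 2 then attacks the methoxy-bearing ring carbon with loss of the reduced iodoarene to give 3, the lactamide arms being expected to shield one face of the bound arene; the closest known chemistry is the racemic PhI(OAc)2-mediated oxidative ketalisation–intramolecular Diels–Alder of 2-methoxyphenols with alkenols and the chiral aryl-iodide-mediated dearomatisation of phenols by tethered nucleophiles, enantiocontrol over an external alcohol being the untested element. On warming, the electron-poor cyclohexadienone diene of 3 adds its tethered 1,1-disubstituted alkene in a concerted, suprafacial [4+2] cycloaddition. The cyclohexene ring closes by the cycloaddition itself (bonds C4–C5 and C1–C6), and the oxolane closes as the five-membered ring spanned by the ketal carbon, the tether O–CH2, the inner alkene carbon and the adjacent diene terminus, the only terminus a three-atom tether can reach. The ketal carbon is set by the chiral iodane; C1 and C4 are necessarily cis as bridgeheads, and C5 is fixed relative to the ketal carbon because the alkene can only add to the diene face carrying the tether oxygen, which places CH2O syn and CH3 anti to the ketal bridge. The step needs attack of the alcohol at C–OMe and not at the methyl-bearing para carbon, secured by the methoxy group stabilising positive charge there, and it needs cycloaddition to outrun dimerisation of 3, secured by the tether and by slow addition of 1.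

Step 2
Reactants: 4 tricyclic keto ketal
Product: 5 tertiary carbinol ketal
Conditions: MeMgBr, THF, −78 → 0 °C
Reagents that add atoms: methylmagnesium bromide, C[Mg]Br
Why: Grignard 1,2-addition to a ketone that cannot enolise (bridgehead and fully substituted ketal α-carbons), expected from the face syn to the ring alkene and away from the C6 methylene so that OH points to the saturated bridge; this carbinol centre becomes sp2 again in step 3, so either epimer serves.

Step 3
Reactants: 5 tertiary carbinol ketal
Product: 8 acetyl lactone, via lactol 6 (not isolated), via hydroxy acid 7 (not isolated)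
Conditions: H5IO6, THF–H2O (3:1), 0 °C → rt
Reagents that add atoms: water, O
Why: Periodic acid serves as acid and oxidant in one pot: the furanoside-like methyl ketal is hydrolysed to lactol 6, whose open α-hydroxy ketone form (as its hydrate) undergoes glycol-type cleavage of the C13–C7 bond to the methyl ketone and acid 7, and the acid lactonises onto the cis CH2OH under the same conditions, no ring stereocentre being involved.

Step 4
Reactants: 8 acetyl lactone
Product: 9 isopropenyl lactone
Conditions: Zn, CH2Br2, TiCl4, THF–CH2Cl2, 0 °C → rt
Reagents that add atoms: dibromomethane, BrCBr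
Why: Takai–Lombardo methylenation is non-basic and ketone-selective, so the lactone survives and the α-stereocentre of the β,γ-unsaturated ketone should neither epimerise nor let the ring double bond move into conjugation.

Step 5
Reactants: 9 isopropenyl lactone
Product: 10 diol
Conditions: LiAlH4, THF, 0 °C
Reagents that add atoms: none
Why: Hydride reduction of a lactone to the 1,4-diol is faster than enolisation at the allylic lactone α-carbon and leaves the two unconjugated alkenes untouched.

Step 6
Reactants: 10 diol
Product: 11 mono-TBDPS ether
Conditions: TBDPSCl (1.05 equiv), imidazole, CH2Cl2, −20 → 0 °C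
Reagents that add atoms: tert-butyl(chloro)diphenylsilane, CC(C)(C)[Si](Cl)(c1ccccc1)c1ccccc1
Why: Sterically controlled monosilylation, the bulky silyl chloride reacting at the CH-bound primary alcohol (C7–OH) faster than at the neopentyl alcohol on quaternary C5.

Step 7
Reactants: 11 mono-TBDPS ether
Product: 12 aldehyde
Conditions: Dess–Martin periodinane, CH2Cl2, rt
Reagents that add atoms: none
Why: Dess–Martin oxidation of the neopentyl primary alcohol gives an aldehyde without α-hydrogen, which can neither epimerise nor enolise, under conditions that spare the silyl ether and both alkenes.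

Step 8
Reactants: 12 aldehyde
Product: 13 E-enoate
Conditions: (MeO)2P(O)CH2CO2Me, NaH, THF, 0 °C → reflux
Reagents that add atoms: trimethyl phosphonoacetate, COC(=O)CP(=O)(OC)OC
Why: Horner–Wadsworth–Emmons olefination adds the two missing chain carbons, the stabilised phosphonate anion giving the E-enoate and tolerating the hindered, non-enolisable aldehyde.

Step 9
Reactants: 13 E-enoate
Product: 14 saturated methyl ester
Conditions: Mg, MeOH, 0 °C → rt
Reagents that add atoms: none
Why: Dissolving-metal conjugate reduction transfers electrons only to the conjugated ester, so the enoate C=C is saturated while the isolated ring and isopropenyl double bonds and the silyl ether remain.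

Step 10
Reactants: 14 saturated methyl ester
Product: 15 hydroxy ester
Conditions: Bu4NF, AcOH, THF, rt → 40 °C
Reagents that add atoms: none
Why: Fluoride-induced desilylation, with acetic acid buffering to keep the liberated alkoxide from attacking the methyl ester.

Step 11
Reactants: 15 hydroxy ester; 16 umbelliferone
Product: 17 coumarin ether methyl ester
Conditions: PPh3, DIAD, THF, 0 °C → rt
Reagents that add atoms: none
Why: Mitsunobu etherification, the acidic phenol of 16 displacing the activated primary oxyphosphonium at a CH2 carbon under neutral conditions that spare the isopropenyl group, the ester and the coumarin.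

Step 12
Reactants: 17 coumarin ether methyl ester
Product: 18 target acid
Conditions: LiOH·H2O, THF–H2O, 0 °C → rt; then 1 M HCl to pH 2–3, 0 °C
Reagents that add atoms: lithium hydroxide (hydroxide oxygen), [Li+].[OH-]
Why: Saponification of the unhindered methyl ester, any hydroxide-opened coumarin (cis-coumarinate) reclosing on the brief cold acidification, which is too mild to protonate the isopropenyl group.

**Compound list**

1 | 2-methoxy-4-methylphenol (creosol) | Cc1ccc(O)c(OC)c1 | starting material
2 | 2-methylprop-2-en-1-ol (methallyl alcohol) | C=C(C)CO | starting material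
3 | (6R)-6-methoxy-4-methyl-6-[(2-methylprop-2-en-1-yl)oxy]cyclohexa-2,4-dien-1-one (mixed quinone ketal) | O=C1C=CC(C)=C[C@@]1(OC)OCC(C)=C | intermediate (not isolated)
4 | tricyclic keto ketal: 3-methoxy-5,8-dimethylbicyclo[2.2.2]oct-5-en-2-one with an O–CH2 link from C3 to C8 (oxolane); OMe and the C8 methyl both on the side of the alkene bridge | O=C1[C@@H]2C=C(C)[C@@H]3[C@@]1(OC)OC[C@]3(C)C2 | intermediate
5 | tertiary carbinol ketal: as 4 with C2 now C(OH)CH3, OH toward the saturated bridge, CH3 toward the alkene | C[C@]1(O)[C@@H]2C=C(C)[C@@H]3[C@@]1(OC)OC[C@]3(C)C2 | intermediate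
6 | lactol: as 5 with OH in place of OMe at the ketal carbon | C[C@]1(O)[C@@H]2C=C(C)[C@@H]3[C@@]1(O)OC[C@]3(C)C2 | intermediate (not isolated)
7 | hydroxy acid: cyclohexene with C1 acetyl, C3 methyl, C4 CO2H, C5 CH3 and CH2OH; acetyl, CO2H and CH2OH mutually cis | CC(=O)[C@@H]1C=C(C)[C@H](C(=O)O)[C@](C)(CO)C1 | intermediate (not isolated)
8 | acetyl lactone: cis-fused γ-lactone C4–C(=O)–O–CH2–C5, C1 acetyl on the lactone face, C5 methyl on the opposite face | CC(=O)[C@@H]1C=C(C)[C@@H]2C(=O)OC[C@]2(C)C1 | intermediate
9 | isopropenyl lactone: as 8 with C(CH3)=CH2 in place of acetyl | C=C(C)[C@@H]1C=C(C)[C@@H]2C(=O)OC[C@]2(C)C1 | intermediate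
10 | diol: cyclohexene with C1 isopropenyl, C4 CH2OH and C5 CH2OH all cis, C5 methyl trans | C=C(C)[C@@H]1C=C(C)[C@H](CO)[C@](C)(CO)C1 | intermediate
11 | mono-TBDPS ether: 10 silylated at the C4 CH2OH | C=C(C)[C@@H]1C=C(C)[C@H](CO[Si](c2ccccc2)(c2ccccc2)C(C)(C)C)[C@](C)(CO)C1 | intermediate
12 | aldehyde: 11 with CHO on C5 | C=C(C)[C@@H]1C=C(C)[C@H](CO[Si](c2ccccc2)(c2ccccc2)C(C)(C)C)[C@](C)(C=O)C1 | intermediate
13 | E-enoate: methyl (E)-propenoate arm on C5 | C=C(C)[C@@H]1C=C(C)[C@H](CO[Si](c2ccccc2)(c2ccccc2)C(C)(C)C)[C@](C)(/C=C/C(=O)OC)C1 | intermediate
14 | saturated methyl ester: methyl propanoate arm on C5, silyl ether retained | C=C(C)[C@@H]1C=C(C)[C@H](CO[Si](c2ccccc2)(c2ccccc2)C(C)(C)C)[C@](C)(CCC(=O)OC)C1 | intermediate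
15 | hydroxy ester: methyl 3-[(1R,2R,5S)-2-(hydroxymethyl)-1,3-dimethyl-5-(prop-1-en-2-yl)cyclohex-3-en-1-yl]propanoate | C=C(C)[C@@H]1C=C(C)[C@H](CO)[C@](C)(CCC(=O)OC)C1 | intermediate
16 | umbelliferone (7-hydroxycoumarin) | O=c1ccc2ccc(O)cc2o1 | starting material
17 | coumarin ether methyl ester: methyl ester of 18 | C=C(C)[C@@H]1C=C(C)[C@H](COc2ccc3ccc(=O)oc3c2)[C@](C)(CCC(=O)OC)C1 | intermediate
18 | 3-[(1R,2R,5S)-1,3-dimethyl-2-{[(2-oxo-2H-chromen-7-yl)oxy]methyl}-5-(prop-1-en-2-yl)cyclohex-3-en-1-yl]propanoic acid | C=C(C)[C@@H]1C=C(C)[C@H](COc2ccc3ccc(=O)oc3c2)[C@](C)(CCC(=O)O)C1 | target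

**Step count**

Total: 12 steps. Longest linear sequence: 12 steps (from 1 and 2 to 18); 16 enters at step 11.

**Steps most likely to fail**

Step 1 (enantiocontrol in the dearomatisation). The external alcohol may be delivered to the iodine-bound phenol with little facial discrimination. Acid-catalysed alkoxy exchange at the mixed ketal before cycloaddition may also erode whatever selectivity is reached. The fallback uses known chemistry and sets out again from 1 and 2. The racemic tandem oxidative ketalisation–intramolecular Diels–Alder is run with achiral PhI(OAc)2 in CH2Cl2 and excess 2 at room temperature, which should give racemic keto ketal F1. Its enantiomers are separated by preparative chromatography on a cellulose tris(3,5-dimethylphenylcarbamate) stationary phase. The enantiomer identical with 4 rejoins the route at 4.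

Step 3 (one-pot hydrolysis and cleavage). The inductively deactivated α-hydroxy ketal may hydrolyse only slowly at the acidity periodic acid provides. The β,γ-unsaturated methyl ketone, once formed, may lose its C1 configuration or let the ring double bond move into conjugation while it stays in the acidic aqueous oxidant. The fallback sets out from 5, separates the two events and moves the C–C cleavage to a non-aqueous medium. Hydrolysis alone (1 M HCl, THF, rt) is carried out with isolation of lactol 6, at a stage where no enolisable ketone is present. Pb(OAc)4 in MeOH–benzene at 0 °C then cleaves the open α-ketol through its methyl hemiketal and should give hydroxy methyl ester F2. This is closed with catalytic pyridinium p-toluenesulfonate in CH2Cl2 to 8, where the route is rejoined.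

Step 6 (discrimination of two primary alcohols). The silyl chloride may not distinguish well enough between the two hydroxyls, both of which are flanked by substituted carbons, so that regioisomeric and doubly silylated material forms. The fallback sets out from 10 and replaces reagent-controlled silylation by enzyme-controlled acylation with a protecting group that leaves in the reduction flask. Immobilised Candida antarctica lipase B with vinyl acetate in tert-butyl methyl ether at room temperature should acylate only the CH-bound carbinol, since neopentyl carbinols are poor substrates, giving monoacetate F3. Dess–Martin oxidation gives acetoxy aldehyde F4, and Horner–Wadsworth–Emmons olefination as in step 8 gives acetoxy enoate F5. Mg in MeOH reduces this to saturated acetoxy ester F6. K2CO3 added to the same methanol solution removes the acetate, the methyl ester being inert to methanolysis. The route is rejoined at 15 and the fluoride step is no longer needed.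

**Further compounds**

F1 | step 1 | racemic keto ketal (4 and its mirror image, 1:1) | O=C1[C@@H]2C=C(C)[C@@H]3[C@@]1(OC)OC[C@]3(C)C2.O=C1[C@H]2C=C(C)[C@H]3[C@]1(OC)OC[C@@]3(C)C2
F2 | step 3 | hydroxy methyl ester (methyl ester of 7) | CC(=O)[C@@H]1C=C(C)[C@H](C(=O)OC)[C@](C)(CO)C1
F3 | step 6 | monoacetate of 10 at the C4 CH2OH | C=C(C)[C@@H]1C=C(C)[C@H](COC(C)=O)[C@](C)(CO)C1
F4 | step 6 | acetoxy aldehyde | C=C(C)[C@@H]1C=C(C)[C@H](COC(C)=O)[C@](C)(C=O)C1
F5 | step 6 | acetoxy E-enoate | C=C(C)[C@@H]1C=C(C)[C@H](COC(C)=O)[C@](C)(/C=C/C(=O)OC)C1
F6 | step 6 | saturated acetoxy ester | C=C(C)[C@@H]1C=C(C)[C@H](COC(C)=O)[C@](C)(CCC(=O)OC)C1
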